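**Retrosynthetic overview**
- Target ⇐ β-acetoxymethyl lactone (E1cB loss of AcOH unmasks the exo-methylene last) ⇐ 14-membered ring closed at C12–C13 by nickel-catalysed alkyne–aldehyde reductive macrocyclisation.
- Seven-membered lactone ⇐ Baeyer–Villiger ring expansion of a cyclohexanone; the quaternary C4 migrates to oxygen with retention.
- Cyclohexanone with C4/C5 ⇐ one-flask enantioselective epoxidation/semipinacol ring expansion of a 1-alkenylcyclopentanol; C1 then comes from asymmetric vinyl conjugate addition to the derived enone, C17 from hydroxymethylation.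
- Alkenylcyclopentanol ⇐ Negishi coupling of a Z vinyl iodide (from 1-ethynylcyclopentan-1-ol) with a homoallylic bromide (from but-3-yn-1-ol, formaldehyde and a propynyl Grignard reagent).
- Ring order: cyclopentane (bought) → cyclohexanone → oxepan-2-one → 14-membered carbocycle.

Assumption: atom labels follow the cembrane skeleton (C1 = lactone-ring CH, C4 = O-bearing quaternary carbon, C5 = acetoxy carbon, C13 = carbinol carbon, C15/C16/C17 = α-carbon, carbonyl and methylene of the lactone), and the (R,R)-bishydroxamic acid ligand is taken to give the (2S,3S)-epoxide, its enantiomer being used if the facial sense proves opposite.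

**Route**

Step 1
Reactants: 1 but-3-yn-1-ol
Product: 2 (2E)-3-methylpent-2-ene-1,5-diol
Conditions: AlMe3 (3 equiv), Cp2ZrCl2 (0.25 equiv), CH2Cl2, 0 → 25 °C; then n-BuLi, (CH2O)n, THF, −78 → 25 °C
Reagents that add atoms: trimethylaluminium, C[Al](C)C; formaldehyde (from paraformaldehyde), C=O
Why: Zirconium-catalysed Negishi carboalumination adds Me and Al syn across the alkyne with Me on the internal carbon, and the derived alanate is hydroxymethylated with retention, which fixes the E geometry of the future C8=C9 alkene.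

Step 2
Reactants: 2 (2E)-3-methylpent-2-ene-1,5-diol
Product: 3 (2E)-1,5-dibromo-3-methylpent-2-ene
Conditions: CBr4 (2.4 equiv), PPh3 (2.4 equiv), CH2Cl2, 0 °C
Reagents that add atoms: carbon tetrabromide, BrC(Br)(Br)Br
Why: Appel bromination converts both primary alcohols under neutral conditions, so the allylic position does not transpose and the alkene geometry is kept.

Step 3
Reactants: 3 (2E)-1,5-dibromo-3-methylpent-2-ene; 4 prop-1-yn-1-ylmagnesium bromide
Product: 5 (5E)-8-bromo-6-methyloct-5-en-2-yne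
Conditions: CuBr·SMe2 (5 mol%), THF, −30 → 0 °C
Reagents that add atoms: none
Why: Copper-catalysed SN2 coupling of the alkynyl Grignard reagent occurs only at the allylic bromide, which is far more reactive than the homoallylic one, giving the skipped enyne with the alkene geometry intact.

Step 4
Reactants: 6 1-ethynylcyclopentan-1-ol
Product: 7 1-[(1Z)-1-iodoprop-1-en-2-yl]cyclopentan-1-ol
Conditions: MeMgBr (3.5 equiv), CuI (15 mol%), THF, −20 → 25 °C; then I2, −78 → 0 °C
Reagents that add atoms: methylmagnesium bromide, C[Mg]Br; iodine, II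
Why: Alkoxide-directed, CuI-catalysed anti-carbomagnesiation of the propargylic alcohol places Me on the carbinol-proximal carbon and magnesium in a five-membered chelate, and iodinolysis with retention gives the Z iodide (I cis to the carbinol carbon).

Step 5
Reactants: 5 (5E)-8-bromo-6-methyloct-5-en-2-yne; 7 1-[(1Z)-1-iodoprop-1-en-2-yl]cyclopentan-1-ol
Product: 9 1-[(2Z,6E)-6-methylundeca-2,6-dien-9-yn-2-yl]cyclopentan-1-ol, via alkylzinc bromide 8 (not isolated)
Conditions: Zn dust (2 equiv), I2 (5 mol%), DMA, 70 °C; then 7 (0.65 equiv), Pd(OAc)2 (2 mol%), SPhos (4 mol%), THF, 25 °C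
Reagents that add atoms: none
Why: Zinc insertion into the primary bromide followed by Negishi sp3–sp2 cross-coupling forms C5–C6 with retention at the alkenyl iodide, so the carbinol carbon and C6 end up cis on the C4=C5 alkene as the later stereospecific shift requires.

Step 6
Reactants: 9 1-[(2Z,6E)-6-methylundeca-2,6-dien-9-yn-2-yl]cyclopentan-1-ol
Product: 12 (1S,4E)-4-methyl-1-[(1R)-1-methyl-2-oxocyclohexyl]non-4-en-7-yn-1-yl acetate, via epoxy alcohol 10 (not isolated), via hydroxy ketone 11 (not isolated)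
Conditions: Hf(OtBu)4 (10 mol%), (R,R)-bishydroxamic acid ligand from (1R,2R)-cyclohexane-1,2-diamine (12 mol%), cumene hydroperoxide (1.1 equiv), toluene, 0 °C; then 45 °C; then Ac2O, Et3N, DMAP, 0 → 25 °C
Reagents that add atoms: cumene hydroperoxide, CC(C)(OO)c1ccccc1; acetic anhydride, CC(=O)OC(C)=O
Why: Proposed new method: one chiral tetravalent-hafnium bishydroxamate first epoxidises the tertiary allylic alcohol enantioselectively (hydroxyl-directed, so the remote C8=C9 alkene is spared) and, on warming, the still-bound epoxy alkoxide, held as an O,O-chelate that makes hafnium a Lewis acid at the epoxide oxygen, ionises at the tertiary C4–O bond while an antiperiplanar ring C–C bond of the cyclopentanol migrates (semipinacol 1,2-shift, expected to outrun cation–olefin capture by the distant alkene because the alkoxide pushes), so the five-membered carbinol becomes the six-membered ketone with inversion at C4 and retention at C5, the Z alkene and the (2S,3S)-epoxide thereby fixing 4R,5S, after which the aldolate is acetylated in the same flask; the closest known reactions are the Hf(OtBu)4/bishydroxamic acid epoxidation of tertiary allylic alcohols and the Lewis-acid semipinacol ring expansion of 2,3-epoxy alcohols, which have not been merged under one chiral catalyst.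

Step 7
Reactants: 12 (1S,4E)-4-methyl-1-[(1R)-1-methyl-2-oxocyclohexyl]non-4-en-7-yn-1-yl acetate
Product: 13 (1S,4E)-4-methyl-1-[(1R)-1-methyl-2-oxocyclohex-3-en-1-yl]non-4-en-7-yn-1-yl acetate
Conditions: IBX (2.2 equiv), 4-methoxypyridine N-oxide (2.2 equiv), DMSO, 25 °C
Reagents that add atoms: none
Why: IBX dehydrogenation of the ketone can only run toward C15–C1 because C4 is quaternary, giving the enone needed to introduce C14 at C1.

Step 8
Reactants: 13 (1S,4E)-4-methyl-1-[(1R)-1-methyl-2-oxocyclohex-3-en-1-yl]non-4-en-7-yn-1-yl acetate; 14 potassium ethenyltrifluoroborate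
Product: 15 (1S,4E)-1-[(1R,4S)-4-ethenyl-1-methyl-2-oxocyclohexyl]-4-methylnon-4-en-7-yn-1-yl acetate
Conditions: [Rh(cod)2]BF4 (3 mol%), (S)-BINAP (3.3 mol%), toluene/H2O (4:1), 100 °C
Reagents that add atoms: none
Why: Hayashi–Miyaura rhodium-catalysed asymmetric 1,4-addition: the vinylrhodium/(S)-BINAP species, which gives (S)-3-substituted ketones from cyclohex-2-enone, inserts the enone on the face trans to the C5 side chain under catalyst control and so sets C1.

Step 9
Reactants: 15 (1S,4E)-1-[(1R,4S)-4-ethenyl-1-methyl-2-oxocyclohexyl]-4-methylnon-4-en-7-yn-1-yl acetate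
Product: 17 (1S,4E)-1-[(1R,3S,4R)-4-ethenyl-3-(hydroxymethyl)-1-methyl-2-oxocyclohexyl]-4-methylnon-4-en-7-yn-1-yl acetate, via silyl enol ether 16 (not isolated)
Conditions: TMSOTf (1.2 equiv), Et3N (1.5 equiv), CH2Cl2, −78 → 0 °C; then aq. HCHO, Yb(OTf)3 (10 mol%), THF, 25 °C
Reagents that add atoms: formaldehyde, C=O
Why: Soft enolisation with TMSOTf/Et3N is selective for the ketone over the acetate and regiospecific (only C15 has α-hydrogens), and the Yb(OTf)3-catalysed Mukaiyama aldol reaction with aqueous formaldehyde installs C17 anti to the vinyl group at a centre that is erased in step 14.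

Step 10
Reactants: 17 (1S,4E)-1-[(1R,3S,4R)-4-ethenyl-3-(hydroxymethyl)-1-methyl-2-oxocyclohexyl]-4-methylnon-4-en-7-yn-1-yl acetate
Product: 18 (1S,4E)-1-[(1R,3S,4R)-3-(acetoxymethyl)-4-ethenyl-1-methyl-2-oxocyclohexyl]-4-methylnon-4-en-7-yn-1-yl acetate
Conditions: Ac2O, pyridine, DMAP (cat.), CH2Cl2, 0 °C
Reagents that add atoms: acetic anhydride, CC(=O)OC(C)=O
Why: Standard acylation of the primary alcohol makes C17–OAc the leaving group for the last step while masking the reactive α-methylene carbonyl through the oxidation and nickel steps.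

Step 11
Reactants: 18 (1S,4E)-1-[(1R,3S,4R)-3-(acetoxymethyl)-4-ethenyl-1-methyl-2-oxocyclohexyl]-4-methylnon-4-en-7-yn-1-yl acetate
Product: 19 [(3S,4R,7R)-7-[(1S,4E)-1-acetoxy-4-methylnon-4-en-7-yn-1-yl]-4-ethenyl-7-methyl-2-oxooxepan-3-yl]methyl acetate
Conditions: (Me3SiO)2 (3 equiv), TMSOTf (0.2 equiv), CH2Cl2, −40 → −10 °C
Reagents that add atoms: bis(trimethylsilyl) peroxide, C[Si](C)(C)OO[Si](C)(C)C
Why: Baeyer–Villiger ring expansion: the silyl peroxide adds to the TMSOTf-activated ketone and the Criegee adduct rearranges by 1,2-shift of the fully substituted C4 (a better migrating group than the secondary C15) with retention, turning C4–C16 into C4–O–C16, while this non-peracid oxidant leaves the trisubstituted alkene, vinyl group and alkyne untouched.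

Step 12
Reactants: 19 [(3S,4R,7R)-7-[(1S,4E)-1-acetoxy-4-methylnon-4-en-7-yn-1-yl]-4-ethenyl-7-methyl-2-oxooxepan-3-yl]methyl acetate
Product: 20 [(3S,4R,7R)-7-[(1S,4E)-1-acetoxy-4-methylnon-4-en-7-yn-1-yl]-7-methyl-2-oxo-4-(2-oxoethyl)oxepan-3-yl]methyl acetate
Conditions: PdCl2(PhCN)2 (10 mol%), CuCl2·2H2O (10 mol%), AgNO2 (5 mol%), t-BuOH/MeNO2 (15:1), O2 (1 atm), 25 °C
Reagents that add atoms: dioxygen, O=O
Why: Nitrite-co-catalysed Wacker oxidation with anti-Markovnikov (aldehyde) selectivity oxidises only the monosubstituted alkene, giving the C13 aldehyde without affecting the trisubstituted alkene or the internal alkyne.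

Step 13
Reactants: 20 [(3S,4R,7R)-7-[(1S,4E)-1-acetoxy-4-methylnon-4-en-7-yn-1-yl]-7-methyl-2-oxo-4-(2-oxoethyl)oxepan-3-yl]methyl acetate
Product: 21 [(1R,3S,4E,7E,11S,12R,15S)-11-acetoxy-4,8,12-trimethyl-14-oxo-3-(triethylsilyloxy)-13-oxabicyclo[10.3.2]heptadeca-4,7-dien-15-yl]methyl acetate
Conditions: Ni(cod)2 (20 mol%), IMes·HCl (20 mol%), KOtBu (20 mol%) pre-mixed, Et3SiH (5 equiv), THF (0.003 M), 25 °C, slow addition of 20
Reagents that add atoms: triethylsilane, CC[SiH](CC)CC
Why: Nickel-catalysed alkyne–aldehyde reductive macrocyclisation (oxanickelacycle, σ-bond metathesis with the silane, reductive elimination) forms C12–C13 and the 14-membered ring, the syn H/C addition giving the E C11=C12 alkene, the small carbene IMes steering C–C formation to the methyl-bearing alkyne carbon, and C13 being set in the cyclisation with the C14 tether pseudo-equatorial on the metallacycle (13S is expected but not secured; see the fallback).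

Step 14
Reactants: 21 [(1R,3S,4E,7E,11S,12R,15S)-11-acetoxy-4,8,12-trimethyl-14-oxo-3-(triethylsilyloxy)-13-oxabicyclo[10.3.2]heptadeca-4,7-dien-15-yl]methyl acetate
Product: 23 (1R,3S,4E,7E,11S,12R)-3-hydroxy-4,8,12-trimethyl-15-methylidene-14-oxo-13-oxabicyclo[10.3.2]heptadeca-4,7-dien-11-yl acetate, via silyl ether 22 (not isolated)
Conditions: DBU (1.5 equiv), CH2Cl2, 0 °C; then HF·pyridine, pyridine, THF, 0 °C
Reagents that add atoms: none
Why: E1cB elimination of acetic acid from the β-acetoxy lactone unveils the exo-methylene while C13–O is still silylated (so the hydroxyl cannot translactonise), and fluoride then removes the silyl group without touching the acetate or the conjugated lactone.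

**Compound list**

1 | but-3-yn-1-ol | C#CCCO | starting material
2 | (2E)-3-methylpent-2-ene-1,5-diol | OCC/C(C)=C/CO | intermediate
3 | (2E)-1,5-dibromo-3-methylpent-2-ene | BrCC/C(C)=C/CBr | intermediate
4 | prop-1-yn-1-ylmagnesium bromide | CC#C[Mg]Br | starting material
5 | (5E)-8-bromo-6-methyloct-5-en-2-yne | BrCC/C(C)=C/CC#CC | intermediate
6 | 1-ethynylcyclopentan-1-ol | C#CC1(O)CCCC1 | starting material
7 | 1-[(1Z)-1-iodoprop-1-en-2-yl]cyclopentan-1-ol | OC1(CCCC1)/C(C)=C\I | intermediate
8 | bromo[(3E)-3-methyloct-3-en-6-yn-1-yl]zinc | Br[Zn]CC/C(C)=C/CC#CC | intermediate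
9 | 1-[(2Z,6E)-6-methylundeca-2,6-dien-9-yn-2-yl]cyclopentan-1-ol | OC1(CCCC1)/C(C)=C\CC/C(C)=C/CC#CC | intermediate
10 | 1-{(2S,3S)-2-methyl-3-[(3E)-3-methyloct-3-en-6-yn-1-yl]oxiran-2-yl}cyclopentan-1-ol | OC1(CCCC1)[C@@]2(C)O[C@H]2CC/C(C)=C/CC#CC | intermediate
11 | (2R)-2-[(1S,4E)-1-hydroxy-4-methylnon-4-en-7-yn-1-yl]-2-methylcyclohexan-1-one | O=C1CCCC[C@]1(C)[C@@H](O)CC/C(C)=C/CC#CC | intermediate
12 | (1S,4E)-4-methyl-1-[(1R)-1-methyl-2-oxocyclohexyl]non-4-en-7-yn-1-yl acetate | O=C1CCCC[C@]1(C)[C@@H](OC(C)=O)CC/C(C)=C/CC#CC | intermediate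
13 | (1S,4E)-4-methyl-1-[(1R)-1-methyl-2-oxocyclohex-3-en-1-yl]non-4-en-7-yn-1-yl acetate | O=C1C=CCC[C@]1(C)[C@@H](OC(C)=O)CC/C(C)=C/CC#CC | intermediate
14 | potassium ethenyltrifluoroborate | C=C[B-](F)(F)F.[K+] | starting material
15 | (1S,4E)-1-[(1R,4S)-4-ethenyl-1-methyl-2-oxocyclohexyl]-4-methylnon-4-en-7-yn-1-yl acetate | O=C1C[C@@H](C=C)CC[C@]1(C)[C@@H](OC(C)=O)CC/C(C)=C/CC#CC | intermediate
16 | trimethylsilyl enol ether of 15 (C15=C16–OSiMe3) | C[Si](C)(C)OC1=C[C@@H](C=C)CC[C@]1(C)[C@@H](OC(C)=O)CC/C(C)=C/CC#CC | intermediate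
17 | (1S,4E)-1-[(1R,3S,4R)-4-ethenyl-3-(hydroxymethyl)-1-methyl-2-oxocyclohexyl]-4-methylnon-4-en-7-yn-1-yl acetate | O=C1[C@H](CO)[C@@H](C=C)CC[C@]1(C)[C@@H](OC(C)=O)CC/C(C)=C/CC#CC | intermediate
18 | (1S,4E)-1-[(1R,3S,4R)-3-(acetoxymethyl)-4-ethenyl-1-methyl-2-oxocyclohexyl]-4-methylnon-4-en-7-yn-1-yl acetate | O=C1[C@H](COC(C)=O)[C@@H](C=C)CC[C@]1(C)[C@@H](OC(C)=O)CC/C(C)=C/CC#CC | intermediate
19 | [(3S,4R,7R)-7-[(1S,4E)-1-acetoxy-4-methylnon-4-en-7-yn-1-yl]-4-ethenyl-7-methyl-2-oxooxepan-3-yl]methyl acetate | O=C1[C@H](COC(C)=O)[C@@H](C=C)CC[C@](C)([C@@H](OC(C)=O)CC/C(C)=C/CC#CC)O1 | intermediate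
20 | [(3S,4R,7R)-7-[(1S,4E)-1-acetoxy-4-methylnon-4-en-7-yn-1-yl]-7-methyl-2-oxo-4-(2-oxoethyl)oxepan-3-yl]methyl acetate | O=C1[C@H](COC(C)=O)[C@@H](CC=O)CC[C@](C)([C@@H](OC(C)=O)CC/C(C)=C/CC#CC)O1 | intermediate
21 | [(1R,3S,4E,7E,11S,12R,15S)-11-acetoxy-4,8,12-trimethyl-14-oxo-3-(triethylsilyloxy)-13-oxabicyclo[10.3.2]heptadeca-4,7-dien-15-yl]methyl acetate | CC(=O)OC[C@H]1C(=O)O[C@]2(C)CC[C@@H]1C[C@H](O[Si](CC)(CC)CC)/C(C)=C/C/C=C(\C)CC[C@@H]2OC(C)=O | intermediate
22 | 13-O-triethylsilyl derivative of the target | C=C1C(=O)O[C@]2(C)CC[C@@H]1C[C@H](O[Si](CC)(CC)CC)/C(C)=C/C/C=C(\C)CC[C@@H]2OC(C)=O | intermediate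
23 | (1R,3S,4E,7E,11S,12R)-3-hydroxy-4,8,12-trimethyl-15-methylidene-14-oxo-13-oxabicyclo[10.3.2]heptadeca-4,7-dien-11-yl acetate | C=C1C(=O)O[C@]2(C)CC[C@@H]1C[C@H](O)/C(C)=C/C/C=C(\C)CC[C@@H]2OC(C)=O | target

**Step count and risks**

Total steps: 14. Longest linear sequence: 13 steps (steps 1–3 and 5–14; step 4 is the one-step side branch).

The three steps most likely to fail:

Step 6, the proposed new step: the hafnium-bound epoxy alkoxide may not rearrange on warming, or the enantioselectivity may be low for this Z trisubstituted alkene. The fallback sets out from 9 and comes back at 11. Compound 9 is epoxidised with the same Hf(OtBu)4/bishydroxamic acid/cumene hydroperoxide system at 0 °C without warming (the known enantioselective epoxidation of tertiary allylic alcohols) and epoxy alcohol 10 is isolated. It is silylated with TMS-imidazole in CH2Cl2 to the epoxy trimethylsilyl ether F1. The known TiCl4-promoted pinacol-type rearrangement of 2,3-epoxy silyl ethers (CH2Cl2, −78 °C, aqueous work-up) then gives hydroxy ketone 11, which is acetylated to 12 as in step 6.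

Step 11: the Baeyer–Villiger oxidation may be slow at this hindered ketone, or the Lewis acid may trigger side reactions of the alkene. The fallback sets out from 18 and comes back at 19. Oxidation with excess mCPBA/NaHCO3 in CH2Cl2, accepting epoxidation of the C8=C9 alkene, gives the epoxy lactone F2. Stereoretentive deoxygenation with triphenylphosphine selenide/TFA (CH2Cl2, 25 °C) restores the E alkene and gives 19.

Step 13: the C13 configuration is not secured by precedent, and the methyl alkyne may partly close in the exo mode. The fallback addresses the C13 configuration; it sets out from 21 (as the C13 epimer mixture) and comes back at 21. HF·pyridine gives the free allylic alcohols, of which the 13S allylic alcohol F3 is the wanted one. Dess–Martin periodinane converges both epimers to the macrocyclic enone F4. Reagent-controlled reduction with (R)-Me-CBS/catecholborane (toluene, −78 °C) returns F3 alone, and TESOTf/2,6-lutidine gives 21.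

**Further compounds**

F1 | step 6 | trimethylsilyl ether of epoxy alcohol 10 | C[Si](C)(C)OC1(CCCC1)[C@@]2(C)O[C@H]2CC/C(C)=C/CC#CC
F2 | step 11 | C8–C9 epoxide of lactone 19 (one of the two trans-epoxide diastereomers drawn) | O=C1[C@H](COC(C)=O)[C@@H](C=C)CC[C@](C)([C@@H](OC(C)=O)CC[C@@]2(C)O[C@@H]2CC#CC)O1
F3 | step 13 | [(1R,3S,4E,7E,11S,12R,15S)-11-acetoxy-3-hydroxy-4,8,12-trimethyl-14-oxo-13-oxabicyclo[10.3.2]heptadeca-4,7-dien-15-yl]methyl acetate (13S allylic alcohol) | CC(=O)OC[C@H]1C(=O)O[C@]2(C)CC[C@@H]1C[C@H](O)/C(C)=C/C/C=C(\C)CC[C@@H]2OC(C)=O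
F4 | step 13 | C13 ketone of F3 (macrocyclic enone) | CC(=O)OC[C@H]1C(=O)O[C@]2(C)CC[C@@H]1CC(=O)/C(C)=C/C/C=C(\C)CC[C@@H]2OC(C)=O
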